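The data were computed with constants of no real substance; the scatter is artificial.

Begin with an easy step: target can be written as y = s·c, where c is the part of the charged starting material that has reacted, and s is target formed per unit of starting material reacted.

| setting | Thursday's | Tuesday's | Sunday's | flask |
|---|---|---|---|---|
| starting material | 1.5 M | 1.5 M | 0.75 M | 1.5 M |
| reagent in the second phase | 1.7 M | 2.6 M | 1.2 M | 1.20 M |
| protic impurity | 0.15 M | 0.15 M | 0.15 M | 0.150 M |
| remark | run made earlier | run made earlier | run made earlier |  |
| time |  |  |  | 15 h |
| volume of the second phase over the first |  |  |  | 1.0 |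

| run | time / h | target / % | starting material / % |
|---|---|---|---|
| Thursday's | 1.00 | 2.1 | 93.4 |
| Thursday's | 1.33 | 3.2 | 91.0 |
| Thursday's | 2.00 | 3.8 | 87.8 |
| Thursday's | 3.00 | 6.5 | 83.6 |
| Thursday's | 5.00 | 13.4 | 76.8 |
| Thursday's | 8.00 | 16.8 | 69.7 |
| Thursday's | 12.0 | 21.6 | 61.5 |
| Tuesday's | 1.50 | 6.0 | 86.2 |
| Tuesday's | 3.00 | 12.4 | 79.6 |
| Tuesday's | 5.00 | 15.0 | 70.2 |
| Tuesday's | 6.00 | 18.4 | 66.4 |
| Tuesday's | 8.00 | 23.7 | 58.7 |
| Tuesday's | 10.0 | 23.4 | 56.4 |
| Tuesday's | 12.0 | 24.2 | 51.1 |
| Sunday's | 2.50 | 7.7 | 81.9 |
| Sunday's | 5.00 | 15.5 | 67.8 |
| Sunday's | 8.00 | 20.3 | 58.4 |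
| Sunday's | 10.0 | 22.7 | 50.8 |
| Sunday's | 12.0 | 21.5 | 46.7 |

(standard deviation of a reading: 1 percentage point)

- in the second phase: reagent in the second phase; everything else is in the first
- charges count per volume of the first phase; a concentration in a rate is the amount of a species over the volume of its own phase; every rate counts per litre of the first phase
- the earlier runs hold the two phases in the same ratio of volumes as the flask asked about

1. how much target there is at 15 h, in percent of the starting material charged
2. part of the starting material charged that has reacted at 15 h

What is s? Thursday's run lies nearest the flask. At its last reading, 12.0 h, it holds 21.6% target with 38.5% reacted, so this selectivity reads s = 0.561.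

But Tuesday's last reading gives 0.495, lower than s. Doesn't s fall? It does at that depth, with 48.9% reacted. Tuesday's reading at 8.00 h, with 41.3% reacted, still gives 0.574, so s can be carried to a flask that reacts less.

And c? Thursday's and Tuesday's runs differ in reagent in the second phase, and their reacted parts at 12.0 h scale with that charge to an empirical power n = 0.563. Scaled to 1.20 M, Thursday's run gives 31.6% at 12.0 h. Its last interval, scaled likewise, adds 5.1 percentage points for the remaining 3.00 h, so c = 36.7%.

Your number? By my reckoning, s·c = 20.6% target.

The forecast gives 19.5% target, lower than mine, with 37% reacted. It expects a selectivity of 0.53, noting: “Target plateaus near 40–50% conversion, suggesting secondary loss”.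

    reagent in the reaction phase + target → over-reacted product (k = 3.10 M⁻¹ h⁻¹)
    starting material + reagent in the reaction phase → target (k = 2.10 M⁻¹ h⁻¹)
    reagent in the reaction phase ⇌ reagent in the second phase, rate k3*([reagent in the reaction phase] - [reagent in the second phase]/K3) per volume of the first phase (partition coefficient = 1.50, kL = 0.0486 h⁻¹)
    starting material + protic impurity → quenched substrate (k = 0.353 M⁻¹ h⁻¹)

The flask gives 19.4% target with 34.6% reacted, and 65% of the starting material is still there at 15.0 h. Its selectivity comes to 0.561, close to the s read from Thursday's run, while my c stood 2.1 points above the flask's. The same flask stopped at 10 h has c = 28.2%; s turns that into 15.8% target, and that flask holds 15.5%.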